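**Retrosynthetic overview**
1. Target 16 ⇐ C‑silyl compound 15 ⇐ bromodiol 13 by a one‑flask double ring closure: ring B (C9–O–C12 tetrahydrofuran) by NBS 5‑exo bromoetherification of the E‑12,13‑olefin, then ring A (C7–O–C10 alkylidene tetrahydrofuran) by Au(I) 5‑exo‑dig addition of 10‑OH to the 6,7‑alkyne.
2. 13 ⇐ cis‑epoxy alcohol 12 (bromide opens propargylic C8 with inversion) ⇐ (Z)‑enynol 11 (hydroxyl‑directed threo epoxidation).
3. 11 ⇐ two Sonogashira couplings: (Z)‑iodoallylic alcohol 6 + chloroenyne 9, then the vinyl chloride + TMS‑acetylene 2.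
4. 6 ⇐ (S)‑propargylic alcohol 5 (trans‑hydroalumination/iodination) ⇐ ynone 3 (Noyori transfer hydrogenation) ⇐ ethyl (E)‑hex‑3‑enoate 1 + 2; 9 ⇐ (Z)‑1,3‑dichloropropene 7 + ethynylmagnesium bromide 8.
5. Stereocontrol: C10 by catalyst, C8/C9 relayed from C10, C12/C13 by anti addition to the E‑olefin during ring B closure.

Assumption: the target is made exactly as drawn (8S,9R,10S,12R,13S; locants in the text follow the C15 chain, C1 = terminal alkyne CH, C15 = CH3).

**Step 1**
Reactants: 1 ethyl (3E)-hex-3-enoate; 2 ethynyl(trimethyl)silane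
Product: 3 (5E)-1-(trimethylsilyl)oct-5-en-1-yn-3-one
Conditions: 2, n-BuLi, THF, −78 °C; BF3·OEt2; then 1, −78 °C
Reagents that add atoms: none
Why: Yamaguchi–Hirao ynone synthesis: the BF3‑complexed lithium acetylide adds once to the ester and the tetrahedral adduct collapses only on work‑up, so there is no over‑addition and no enolisation of the β,γ‑unsaturated ester; no stereocentre is formed.

**Step 2**
Reactants: 3 (5E)-1-(trimethylsilyl)oct-5-en-1-yn-3-one
Product: 5 (3S,5E)-oct-5-en-1-yn-3-ol, via silyl propargylic alcohol 4 (not isolated)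
Conditions: Ru[(S,S)-TsDPEN](p-cymene) (1 mol%), i-PrOH, rt; then K2CO3 (cat.), MeOH, rt
Reagents that add atoms: none
Why: Noyori asymmetric transfer hydrogenation of an alkynyl ketone (the (S,S)-TsDPEN–Ru hydride differentiates the alkynyl from the alkyl flank and gives the (S)-carbinol, C10 of the target, irreversibly and without added base), followed by protodesilylation of the alkynylsilane with methanolic carbonate in the same flask, which does not touch the stereocentre.

**Step 3**
Reactants: 5 (3S,5E)-oct-5-en-1-yn-3-ol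
Product: 6 (1Z,3S,5E)-1-iodoocta-1,5-dien-3-ol
Conditions: Red-Al, THF, 0 °C → rt; then I2, −78 → 0 °C
Reagents that add atoms: iodine (II)
Why: Hydroxyl‑directed trans‑hydroalumination of the propargylic alcohol puts aluminium on the terminal carbon in a five‑membered alkoxyalanate, and iodinolysis with retention gives the (Z)-3-iodoallylic alcohol; the remote E‑olefin and C10 are untouched.

**Step 4**
Reactants: 7 (1Z)-1,3-dichloroprop-1-ene; 8 ethynylmagnesium bromide
Product: 9 (1Z)-1-chloropent-1-en-4-yne
Conditions: CuCl (5 mol%), THF, 0 → 40 °C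
Reagents that add atoms: none
Why: Copper‑catalysed SN2 coupling of an alkynyl Grignard reagent with the allylic chloride; the vinylic chloride is inert and the Z geometry is kept.

**Step 5**
Reactants: 6 (1Z,3S,5E)-1-iodoocta-1,5-dien-3-ol; 9 (1Z)-1-chloropent-1-en-4-yne
Product: 10 (3E,6S,7Z,12Z)-13-chlorotrideca-3,7,12-trien-9-yn-6-ol
Conditions: PdCl2(PPh3)2 (3 mol%), CuI (6 mol%), Et3N, THF, 0 °C → rt
Reagents that add atoms: none
Why: Sonogashira coupling that engages only the vinyl iodide (the alkenyl chloride does not undergo oxidative addition with PPh3 ligands at rt) and keeps both Z olefins; the free alcohol is tolerated.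

**Step 6**
Reactants: 10 (3E,6S,7Z,12Z)-13-chlorotrideca-3,7,12-trien-9-yn-6-ol; 2 ethynyl(trimethyl)silane
Product: 11 (3E,6S,7Z,12Z)-15-(trimethylsilyl)pentadeca-3,7,12-triene-9,14-diyn-6-ol
Conditions: PdCl2(PhCN)2 (5 mol%), CuI (10 mol%), piperidine, rt
Reagents that add atoms: none
Why: Sonogashira coupling of an alkenyl chloride under Alami–Linstrumelle conditions, with retention of the Z geometry, completes the skipped (Z)-enyne by the established 1,3-dichloropropene two‑coupling sequence.

**Step 7**
Reactants: 11 (3E,6S,7Z,12Z)-15-(trimethylsilyl)pentadeca-3,7,12-triene-9,14-diyn-6-ol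
Product: 12 (1S,3E)-1-{(2R,3S)-3-[(4Z)-7-(trimethylsilyl)hept-4-ene-1,6-diyn-1-yl]oxiran-2-yl}hex-3-en-1-ol (cis‑epoxide, threo to the OH; 8S,9R,10S)
Conditions: Ti(Oi-Pr)4 (1.2 equiv), t-BuOOH, 4 Å MS, CH2Cl2, −20 °C
Reagents that add atoms: tert-butyl hydroperoxide (CC(C)(C)OO)
Why: Hydroxyl‑directed titanium/t‑BuOOH epoxidation (Sharpless type, achiral) reacts only at the allylic olefin, and A(1,3) strain in the Z‑allylic alcohol (carbinol H eclipsing the olefin) makes oxygen delivery syn to the OH threo‑selective, so the cis‑epoxide carbons C8 and C9 are set from C10.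

**Step 8**
Reactants: 12 (cis‑epoxy alcohol)
Product: 13 (3E,6S,7R,8R,12Z)-8-bromo-15-(trimethylsilyl)pentadeca-3,12-diene-9,14-diyne-6,7-diol (chain numbering of the target: 8R,9R,10S)
Conditions: LiBr, AcOH, THF, 0 °C
Reagents that add atoms: lithium bromide ([Li+].[Br-])
Why: Regioselective SN2 opening of the alkynyl 2,3‑epoxy alcohol by bromide at the propargylic carbon remote from the hydroxyl (C8) gives inversion at C8 and retention at C9, i.e. the C8 bromide and the threo 9,10‑diol in one step.

**Step 9**
Reactants: 13 (bromodiol)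
Product: 15 (2Z,3S,3aR,5R,6aS)-3-bromo-5-[(1S)-1-bromopropyl]-2-[(3Z)-6-(trimethylsilyl)hex-3-en-5-yn-1-ylidene]hexahydrofuro[3,2-b]furan, via bromotetrahydrofuranol 14 (not isolated)
Conditions: NBS (1.05 equiv), CH2Cl2, −40 → 0 °C, dark; then Ph3PAuNTf2 (5 mol%), rt
Reagents that add atoms: N-bromosuccinimide (O=C1CCC(=O)N1Br)
Why: Proposed new method: a one‑flask bromoetherification/gold cycloisomerisation, in which NBS forms the bromonium ion of the only isolated electron‑rich olefin and 9‑OH closes ring B 5‑exo (anti addition to the E‑olefin gives the erythro C12–O/C13–Br pair, and a chair‑like transition state with the large C9 substituent equatorial and 10‑OH axial avoids the all‑cis tetrahydrofuran and is expected to favour the 2,5‑trans ring, the minor C12 epimer being removed at 15), which leaves 10‑OH as the only hydroxyl so that Ph3PAuNTf2 then effects anti 5‑exo‑dig oxyauration/protodeauration of the 6,7‑alkyne to the cis‑fused ring A with the Z enol ether; the closest known reactions are NBS bromoetherifications of Laurencia‑type alkenols and Au(I) cycloisomerisations of 4‑alkyn‑1‑ols to (Z)-2-alkylidenetetrahydrofurans.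

**Step 10**
Reactants: 15 (C‑silylated bicycle)
Product: 16 (2Z,3S,3aR,5R,6aS)-3-bromo-5-[(1S)-1-bromopropyl]-2-[(3Z)-hex-3-en-5-yn-1-ylidene]hexahydrofuro[3,2-b]furan
Conditions: K2CO3 (0.2 equiv), MeOH, 0 °C
Reagents that add atoms: none
Why: Carbonate‑catalysed methanolysis of the alkynyl C–Si bond (protodesilylation) at 0 °C; the C8 bromide has no anti‑periplanar β‑hydrogen and a β‑oxygen that slows SN2, and no stereocentre is involved.

**Compound list**
1 | ethyl (3E)-hex-3-enoate | CCOC(=O)C/C=C/CC | starting material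
2 | ethynyl(trimethyl)silane | C#C[Si](C)(C)C | starting material
3 | (5E)-1-(trimethylsilyl)oct-5-en-1-yn-3-one | C[Si](C)(C)C#CC(=O)C/C=C/CC | intermediate
4 | (3S,5E)-1-(trimethylsilyl)oct-5-en-1-yn-3-ol | C[Si](C)(C)C#C[C@@H](O)C/C=C/CC | intermediate
5 | (3S,5E)-oct-5-en-1-yn-3-ol | C#C[C@@H](O)C/C=C/CC | intermediate
6 | (1Z,3S,5E)-1-iodoocta-1,5-dien-3-ol | I/C=C\[C@@H](O)C/C=C/CC | intermediate
7 | (1Z)-1,3-dichloroprop-1-ene | ClC/C=C\Cl | starting material
8 | ethynylmagnesium bromide | C#C[Mg]Br | starting material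
9 | (1Z)-1-chloropent-1-en-4-yne | C#CC/C=C\Cl | intermediate
10 | (3E,6S,7Z,12Z)-13-chlorotrideca-3,7,12-trien-9-yn-6-ol | Cl/C=C\CC#C/C=C\[C@@H](O)C/C=C/CC | intermediate
11 | (3E,6S,7Z,12Z)-15-(trimethylsilyl)pentadeca-3,7,12-triene-9,14-diyn-6-ol | C[Si](C)(C)C#C/C=C\CC#C/C=C\[C@@H](O)C/C=C/CC | intermediate
12 | (1S,3E)-1-{(2R,3S)-3-[(4Z)-7-(trimethylsilyl)hept-4-ene-1,6-diyn-1-yl]oxiran-2-yl}hex-3-en-1-ol | C[Si](C)(C)C#C/C=C\CC#C[C@@H]1O[C@@H]1[C@@H](O)C/C=C/CC | intermediate
13 | (3E,6S,7R,8R,12Z)-8-bromo-15-(trimethylsilyl)pentadeca-3,12-diene-9,14-diyne-6,7-diol | C[Si](C)(C)C#C/C=C\CC#C[C@@H](Br)[C@H](O)[C@@H](O)C/C=C/CC | intermediate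
14 | (2R,3S,5R)-2-[(1R,5Z)-1-bromo-8-(trimethylsilyl)oct-5-ene-2,7-diyn-1-yl]-5-[(1S)-1-bromopropyl]oxolan-3-ol | C[Si](C)(C)C#C/C=C\CC#C[C@@H](Br)[C@@H]1O[C@@H]([C@@H](Br)CC)C[C@@H]1O | intermediate
15 | (2Z,3S,3aR,5R,6aS)-3-bromo-5-[(1S)-1-bromopropyl]-2-[(3Z)-6-(trimethylsilyl)hex-3-en-5-yn-1-ylidene]hexahydrofuro[3,2-b]furan | C[Si](C)(C)C#C/C=C\C/C=C1\O[C@H]2C[C@H]([C@@H](Br)CC)O[C@H]2[C@@H]1Br | intermediate
16 | (2Z,3S,3aR,5R,6aS)-3-bromo-5-[(1S)-1-bromopropyl]-2-[(3Z)-hex-3-en-5-yn-1-ylidene]hexahydrofuro[3,2-b]furan | C#C/C=C\C/C=C1\O[C@H]2C[C@H]([C@@H](Br)CC)O[C@H]2[C@@H]1Br | target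

**Step count**
Total steps: 10. Longest linear sequence: 9 (steps 1, 2, 3, 5, 6, 7, 8, 9, 10; step 4 is the side branch).

**Steps most likely to fail, with fallbacks**

Step 9 is the riskiest. The C12 configuration comes from an acyclic diol, so the 2,5‑trans preference may be modest. The gold catalyst must also tolerate succinimide and a propargylic bromide, and must close 5‑exo rather than 6‑endo. The fallback sets out from 12 and comes back at 14. Epoxy alcohol 12 is treated with tetrabutylammonium tribromide in CH2Cl2 at −40 °C under high dilution. The bromonium ion of the 12,13‑olefin is captured 5‑exo by the epoxide oxygen, and bromide opens the resulting bicyclic epoxonium ion at propargylic C8 with inversion. This gives 14 directly with both C–Br bonds, and the facial choice is then governed by exo attack on a bicyclic oxonium ion instead of by the open‑chain diol. 14 is isolated, freed of its C12 epimer, and cyclised with the gold catalyst as a separate operation to 15. This detour makes no new compound (F0).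

Step 7 is next. The slim alkynyl cis substituent may give only a moderate threo:erythro ratio, and the doubly skipped dienediyne and the alkynyl epoxide are sensitive to the Lewis acidic peroxide medium. The fallback sets out from 10 and comes back at 12. The directed titanium/t‑BuOOH epoxidation is run one stage earlier on the chlorotrienynol 10, which carries only one enyne, to give (1S,3E)-1-{(2R,3S)-3-[(4Z)-5-chloropent-4-en-1-yn-1-yl]oxiran-2-yl}hex-3-en-1-ol F1. The threo isomer is purified at this simpler stage, and its vinyl chloride is then coupled with 2 under the conditions of step 6 to give 12. The epoxide is thus installed before the silyl enyne is attached.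

Step 3 is the third. Red‑Al hydroalumination of a terminal secondary propargylic alcohol can over‑reduce to the allylic alcohol or give regio‑ and geometric isomers on iodinolysis. The fallback sets out from 5 and comes back at 6. The terminal alkyne is iodinated (NIS, cat. AgNO3, acetone) to (3S,5E)-1-iodooct-5-en-1-yn-3-ol F2. The iodoalkyne is then reduced cis with diimide (2‑nitrobenzenesulfonylhydrazide, Et3N, THF/i‑PrOH), which attacks it much faster than the isolated E‑olefin, to give 6.

**Further compounds**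
F0 | step 9 | none | none
F1 | step 7 | (1S,3E)-1-{(2R,3S)-3-[(4Z)-5-chloropent-4-en-1-yn-1-yl]oxiran-2-yl}hex-3-en-1-ol | Cl/C=C\CC#C[C@@H]1O[C@@H]1[C@@H](O)C/C=C/CC
F2 | step 3 | (3S,5E)-1-iodooct-5-en-1-yn-3-ol | IC#C[C@@H](O)C/C=C/CC
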